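**Retrosynthetic overview**
1. The C7≡C8 triple bond comes from a sulfone double elimination between a C10 ring sulfone (C7 as CH2SO2Ph) and the C8 aldehyde of C20 crocetindial, whose C8' aldehyde is masked as an acetal.
2. The ring sulfone comes from a (3R)-hydroxy ester; C3 is set by ketoreductase reduction of a β,γ-unsaturated C3 ketone.
3. The only ring is made first, by a Diels–Alder reaction of the 2-silyloxydiene of mesityl oxide with ethyl but-2-ynoate (bonds C4–C5 and C1–C6).
4. Feature used: the tetrasubstituted ring alkene C5=C6 (C5 methyl, C6 bearing C7) lies 1,4 to oxygenated C3 and next to quaternary C1 (CMe2), which is the pattern left by a 2-silyloxydiene adding to an alkynoate that already carries C7.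

Key step: step 2

Assumption: all-E crocetindial is used as purchased and the (R)-selective ketoreductase of step 4 is chosen by screening a commercial enzyme panel; positions are given in carotenoid numbering (ring C1–C6, chain C7–C15 and C15'–C8').

**Step 1**
Reactants: 1 mesityl oxide
Product: 3 2-(tert-butyldimethylsilyloxy)-4-methylpenta-1,3-diene, via lithium dienolate 2 (not isolated)
Conditions: LiN(i-Pr)2 (commercial solution, 1.05 equiv), THF, −78 °C; then TBSCl, DMPU, −78 °C → rt
Reagents that add atoms: tert-butyldimethylsilyl chloride, CC(C)(C)[Si](C)(C)Cl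
Why: Kinetic deprotonation of the enone at the acetyl methyl group gives the cross-conjugated lithium dienolate, and O-silylation of this enolate (silyl enol ether formation) gives the 2-silyloxydiene.

**Step 2**
Reactants: 3 2-(tert-butyldimethylsilyloxy)-4-methylpenta-1,3-diene; 4 ethyl but-2-ynoate
Product: 5 ethyl 4-(tert-butyldimethylsilyloxy)-2,6,6-trimethylcyclohexa-1,4-diene-1-carboxylate
Conditions: AlBr3/AlMe3 (10:1, 30 mol%), toluene/CH2Br2, −20 °C → rt; pyridine then aq. NaHCO3 quench
Reagents that add atoms: none
Why: The AlBr3/AlMe3 pair binds the ester carbonyl of 4 and lowers its LUMO, so diene 3 should add in a concerted but strongly asynchronous [4+2] cycloaddition in which the CH2 terminus of the enol ether (future C4) bonds first to the alkynoate β-carbon (future C5) and the CMe2 terminus (future C1) then closes onto the ester-bearing α-carbon (future C6), while AlMe3 scavenges protons that would destroy the enol ether. The closest known reaction type is the Lewis-acid-promoted Diels–Alder reaction of hindered 4,4-disubstituted 2-silyloxy-1,3-dienes with hindered acceptors and of 2-silyloxydienes with alkynoates. The single six-membered ring is closed by intermolecular [4+2] cycloaddition, both bonds (C4–C5 and C1–C6) forming in one operation; if the process turns stepwise it is a Mukaiyama–Michael addition followed by six-membered ring closure of the aluminium allenolate onto the silyloxyallyl cation at CMe2. No stereocentre is created, because C1 carries two methyl groups and the product is an achiral 1,4-cyclohexadiene that cannot aromatise. The selectivity required is regiochemical: the 2-silyloxy group sends its CH2 terminus to the β-carbon (para orientation of OSi and CO2Et) and the two terminal methyl groups reinforce this by placing the ester carbon next to C1 (ortho orientation), so both substituent effects lead to 5. The linear alkyne keeps contact with the inward methyl group of the s-cis diene to a minimum, which is what should allow the C1–C6 bond between a quaternary and a fully substituted carbon to form.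

**Step 3**
Reactants: 5 ethyl 4-(tert-butyldimethylsilyloxy)-2,6,6-trimethylcyclohexa-1,4-diene-1-carboxylate
Product: 6 ethyl 2,6,6-trimethyl-4-oxocyclohex-1-ene-1-carboxylate
Conditions: 0.5 M aq. HCl (cat.), THF, 0 °C, stopped at full conversion
Reagents that add atoms: none
Why: Acid-catalysed silyl enol ether hydrolysis proceeds by C-protonation at C2 and loss of silanol, so no free enolate is formed and the C5=C6 bond should stay in conjugation with the ester instead of migrating toward the ketone.

**Step 4**
Reactants: 6 ethyl 2,6,6-trimethyl-4-oxocyclohex-1-ene-1-carboxylate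
Product: 7 ethyl (4R)-4-hydroxy-2,6,6-trimethylcyclohex-1-ene-1-carboxylate
Conditions: (R)-selective ketoreductase, NADP+ (cat.), i-PrOH (10% v/v), phosphate buffer pH 6.5, 30 °C
Reagents that add atoms: none
Why: Enzymatic ketone reduction with isopropanol as the terminal reductant; the active site distinguishes the CH2–CMe2 side from the CH2–C(Me)= side of the ketone and delivers hydride to the face that gives the (R)-carbinol (carotenoid C3).

**Step 5**
Reactants: 7 ethyl (4R)-4-hydroxy-2,6,6-trimethylcyclohex-1-ene-1-carboxylate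
Product: 8 ethyl (4R)-4-(tert-butyldimethylsilyloxy)-2,6,6-trimethylcyclohex-1-ene-1-carboxylate
Conditions: TBSCl, imidazole, DMF, rt
Reagents that add atoms: tert-butyldimethylsilyl chloride, CC(C)(C)[Si](C)(C)Cl
Why: Standard silylation of a secondary alcohol, which protects the carbinol from the hydride, bromination and strong-base steps that follow without touching the stereocentre.

**Step 6**
Reactants: 8 ethyl (4R)-4-(tert-butyldimethylsilyloxy)-2,6,6-trimethylcyclohex-1-ene-1-carboxylate
Product: 9 [(4R)-4-(tert-butyldimethylsilyloxy)-2,6,6-trimethylcyclohex-1-en-1-yl]methanol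
Conditions: (i-Bu)2AlH (3 equiv), CH2Cl2, −78 → 0 °C; aq. Rochelle salt
Reagents that add atoms: none
Why: 1,2-Reduction of the hindered α,β-unsaturated ester to the allylic alcohol by an aluminium hydride, as for cyclogeranate esters; the silyl ether is inert.

**Step 7**
Reactants: 9 [(4R)-4-(tert-butyldimethylsilyloxy)-2,6,6-trimethylcyclohex-1-en-1-yl]methanol
Product: 10 (4R)-1-(bromomethyl)-4-(tert-butyldimethylsilyloxy)-2,6,6-trimethylcyclohex-1-ene
Conditions: CBr4, PPh3, CH2Cl2, 0 °C
Reagents that add atoms: carbon tetrabromide, BrC(Br)(Br)Br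
Why: The Appel reaction converts the primary allylic alcohol into the bromide under neutral conditions that spare the silyl ether.

**Step 8**
Reactants: 10 (4R)-1-(bromomethyl)-4-(tert-butyldimethylsilyloxy)-2,6,6-trimethylcyclohex-1-ene; 11 sodium benzenesulfinate
Product: 12 (4R)-4-(tert-butyldimethylsilyloxy)-2,6,6-trimethyl-1-[(phenylsulfonyl)methyl]cyclohex-1-ene
Conditions: PhSO2Na, DMF, rt
Reagents that add atoms: none
Why: SN2 S-alkylation of the sulfinate by the primary allylic bromide gives the allylic sulfone, the usual way to cyclogeranyl sulfones.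

**Step 9**
Reactants: 13 crocetindial (all-E)
Product: 14 crocetindial mono(neopentyl glycol) acetal
Conditions: 2,2-dimethylpropane-1,3-diol (1.0 equiv), pyridinium p-toluenesulfonate (cat.), CH2Cl2, 4 Å molecular sieves, rt; chromatography, dial and bis-acetal recycled
Reagents that add atoms: 2,2-dimethylpropane-1,3-diol, OCC(C)(C)CO
Why: Acid-catalysed acetalisation with a limiting amount of diol should give a statistical mixture from which the mono-acetal of the C2-symmetric dial is separated, leaving one aldehyde (C8) free for coupling.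

**Step 10**
Reactants: 12 ring sulfone; 14 crocetindial mono(neopentyl glycol) acetal
Product: 19 (3R)-3-(tert-butyldimethylsilyloxy)-7,8-didehydro-8'-apo-β-caroten-8'-al neopentyl glycol acetal, via lithiated sulfone 15 (not isolated), via lithium alkoxide 16 (not isolated), via phosphate ester 17 (not isolated), via vinyl sulfone 18 (not isolated)
Conditions: LiN(SiMe3)2 (1.1 equiv), THF, −78 °C; 14; ClP(O)(OEt)2 (1.2 equiv), −78 °C; LiN(SiMe3)2 (4 equiv), −78 °C → rt, dark
Reagents that add atoms: none
Why: One-pot sulfone double elimination: Julia-type addition of the α-sulfonyl carbanion to the enal forms C7–C8, phosphorylation turns the C8 oxygen into a leaving group, base-induced loss of diethyl phosphate gives the vinyl sulfone and a second elimination of benzenesulfinate should give the C7≡C8 triple bond while the E-polyene, acetal and silyl ether are untouched.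

**Step 11**
Reactants: 19 (3R)-3-(tert-butyldimethylsilyloxy)-7,8-didehydro-8'-apo-β-caroten-8'-al neopentyl glycol acetal
Product: 20 (3R)-3-hydroxy-7,8-didehydro-8'-apo-β-caroten-8'-al (target)
Conditions: 48% aq. HF, MeCN/THF, 0 °C → rt, dark, argon
Reagents that add atoms: water, O
Why: Aqueous HF cleaves the silyl ether at silicon and hydrolyses the polyenyl dioxane acetal through its highly stabilised oxocarbenium ion, so a single global deprotection should release the C3 alcohol and the C8' aldehyde without involving the stereocentre.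

**Compound list**
1 | mesityl oxide (4-methylpent-3-en-2-one) | CC(=O)C=C(C)C | starting material
2 | lithium 4-methylpenta-1,3-dien-2-olate | [Li+].[O-]C(=C)C=C(C)C | intermediate
3 | 2-(tert-butyldimethylsilyloxy)-4-methylpenta-1,3-diene | C=C(O[Si](C)(C)C(C)(C)C)C=C(C)C | intermediate
4 | ethyl but-2-ynoate | CC#CC(=O)OCC | starting material
5 | ethyl 4-(tert-butyldimethylsilyloxy)-2,6,6-trimethylcyclohexa-1,4-diene-1-carboxylate | CC1=C(C(=O)OCC)C(C)(C)C=C(O[Si](C)(C)C(C)(C)C)C1 | intermediate
6 | ethyl 2,6,6-trimethyl-4-oxocyclohex-1-ene-1-carboxylate | CC1=C(C(=O)OCC)C(C)(C)CC(=O)C1 | intermediate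
7 | ethyl (4R)-4-hydroxy-2,6,6-trimethylcyclohex-1-ene-1-carboxylate | CC1=C(C(=O)OCC)C(C)(C)C[C@H](O)C1 | intermediate
8 | ethyl (4R)-4-(tert-butyldimethylsilyloxy)-2,6,6-trimethylcyclohex-1-ene-1-carboxylate | CC1=C(C(=O)OCC)C(C)(C)C[C@H](O[Si](C)(C)C(C)(C)C)C1 | intermediate
9 | [(4R)-4-(tert-butyldimethylsilyloxy)-2,6,6-trimethylcyclohex-1-en-1-yl]methanol | CC1=C(CO)C(C)(C)C[C@H](O[Si](C)(C)C(C)(C)C)C1 | intermediate
10 | (4R)-1-(bromomethyl)-4-(tert-butyldimethylsilyloxy)-2,6,6-trimethylcyclohex-1-ene | CC1=C(CBr)C(C)(C)C[C@H](O[Si](C)(C)C(C)(C)C)C1 | intermediate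
11 | sodium benzenesulfinate | [Na+].[O-]S(=O)c1ccccc1 | starting material
12 | (4R)-4-(tert-butyldimethylsilyloxy)-2,6,6-trimethyl-1-[(phenylsulfonyl)methyl]cyclohex-1-ene | CC1=C(CS(=O)(=O)c2ccccc2)C(C)(C)C[C@H](O[Si](C)(C)C(C)(C)C)C1 | intermediate
13 | crocetindial (all-E 8,8'-diapocarotene-8,8'-dial) | O=C/C(C)=C/C=C/C(C)=C/C=C/C=C(C)/C=C/C=C(\C)C=O | starting material
14 | (2E,4E,6E,8E,10E,12E,14E)-15-(5,5-dimethyl-1,3-dioxan-2-yl)-2,6,11-trimethylhexadeca-2,4,6,8,10,12,14-heptaenal (crocetindial mono-acetal) | O=C/C(C)=C/C=C/C(C)=C/C=C/C=C(C)/C=C/C=C(\C)C1OCC(C)(C)CO1 | intermediate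
15 | C7-lithiated sulfone derived from 12 | CC1=C([CH-]S(=O)(=O)c2ccccc2)C(C)(C)C[C@H](O[Si](C)(C)C(C)(C)C)C1.[Li+] | intermediate
16 | lithium C8-alkoxide of the C7-sulfonyl adduct of 12 and 14 (mixture of C7/C8 diastereomers) | CC1=C(C(S(=O)(=O)c2ccccc2)C([O-])/C(C)=C/C=C/C(C)=C/C=C/C=C(C)/C=C/C=C(\C)C2OCC(C)(C)CO2)C(C)(C)C[C@H](O[Si](C)(C)C(C)(C)C)C1.[Li+] | intermediate
17 | C8 diethyl phosphate of the C7-sulfonyl adduct (mixture of C7/C8 diastereomers) | CC1=C(C(S(=O)(=O)c2ccccc2)C(OP(=O)(OCC)OCC)/C(C)=C/C=C/C(C)=C/C=C/C=C(C)/C=C/C=C(\C)C2OCC(C)(C)CO2)C(C)(C)C[C@H](O[Si](C)(C)C(C)(C)C)C1 | intermediate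
18 | C7-phenylsulfonyl C7=C8 vinyl sulfone (E/Z mixture at C7=C8) | CC1=C(C(S(=O)(=O)c2ccccc2)=C/C(C)=C/C=C/C(C)=C/C=C/C=C(C)/C=C/C=C(\C)C2OCC(C)(C)CO2)C(C)(C)C[C@H](O[Si](C)(C)C(C)(C)C)C1 | intermediate
19 | (3R)-3-(tert-butyldimethylsilyloxy)-7,8-didehydro-8'-apo-β-caroten-8'-al 5,5-dimethyl-1,3-dioxane acetal | CC1=C(C#C/C(C)=C/C=C/C(C)=C/C=C/C=C(C)/C=C/C=C(\C)C2OCC(C)(C)CO2)C(C)(C)C[C@H](O[Si](C)(C)C(C)(C)C)C1 | intermediate
20 | (3R)-3-hydroxy-7,8-didehydro-8'-apo-β-caroten-8'-al (CNP0269043.1) | CC1=C(C#C/C(C)=C/C=C/C(C)=C/C=C/C=C(C)/C=C/C=C(\C)C=O)C(C)(C)C[C@H](O)C1 | target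

**Totals**
Total step count: 11. Longest linear sequence: 10 steps (steps 1–8, 10 and 11, from mesityl oxide); step 9 is a one-step branch from crocetindial.

**Steps most likely to fail**

Step 2. The cycloaddition may stall because the inward methyl group disfavours the s-cis diene conformer. The activated alkynoate may also be consumed by Mukaiyama–Michael addition without ring closure or by [2+2] closure to a cyclobutene, and the silyl enol ether may be lost to the Lewis acid. The fallback sets out from 1 and builds the ring by annulation instead of cycloaddition. BF3·OEt2-promoted Michael–aldol condensation of 1 with ethyl acetoacetate (CCOC(=O)CC(C)=O) should give the conjugated enone ethyl 2,6,6-trimethyl-4-oxocyclohex-2-ene-1-carboxylate F1. Deconjugation of F1 follows: KOt-Bu in THF at 0 °C forms the extended dienolate, and an inverse quench into cold aqueous AcOH protonates it kinetically at the α-carbon (C4). This moves the double bond to C5=C6 and comes back to the route at 6.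

Step 10. The hindered sulfone anion may add reversibly. The second elimination may also be outrun by deprotonation at ring C4 or at chain methyl groups vinylogous to the sulfone, so that the vinyl sulfone stalls or drifts to allene or retro-type products. The fallback sets out from 12 and 14 and replaces the base-induced loss of sulfinate by a reductive elimination. Addition of lithiated 12 to 14 at −78 °C with a cold AcOH quench gives the β-hydroxy sulfone F2. Dess–Martin oxidation gives the β-keto sulfone F3. NaH and ClP(O)(OEt)2 in THF convert it regiospecifically into the C7-sulfonyl C8-enol diethyl phosphate F4. Reductive elimination with sodium amalgam (Na/Hg) in THF/DMSO at −20 °C removes sulfinate and phosphate, forms C7≡C8 and comes back to the route at 19.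

Step 4. The enzyme may discriminate poorly between the two CH2-flanked sides of the ketone, and during the long aqueous incubation the C5=C6 bond may migrate into conjugation with the ketone. The fallback sets out from 6. Fast Luche reduction (NaBH4, CeCl3·7H2O, MeOH, −78 °C) gives racemic ethyl 4-hydroxy-2,6,6-trimethylcyclohex-1-ene-1-carboxylate F5. Lipase-catalysed kinetic resolution (Burkholderia cepacia lipase, vinyl acetate, MTBE, rt) is expected to acylate the (R)-enantiomer, with the gem-dimethyl side acting as the large group; the configuration is to be confirmed. This gives ethyl (4R)-4-acetoxy-2,6,6-trimethylcyclohex-1-ene-1-carboxylate F6 and leaves ethyl (4S)-4-hydroxy-2,6,6-trimethylcyclohex-1-ene-1-carboxylate F7, which is separated. Methanolysis of F6 (K2CO3, MeOH, 0 °C) comes back to the route at 7.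

**Further compounds**
F1 | step 2 | ethyl 2,6,6-trimethyl-4-oxocyclohex-2-ene-1-carboxylate (racemic) | CCOC(=O)C1C(C)=CC(=O)CC1(C)C
F2 | step 10 | C8-hydroxy C7-phenylsulfonyl adduct of 12 and 14 (mixture of C7/C8 diastereomers) | CC1=C(C(S(=O)(=O)c2ccccc2)C(O)/C(C)=C/C=C/C(C)=C/C=C/C=C(C)/C=C/C=C(\C)C2OCC(C)(C)CO2)C(C)(C)C[C@H](O[Si](C)(C)C(C)(C)C)C1
F3 | step 10 | C8-oxo C7-phenylsulfonyl compound (β-keto sulfone, mixture at C7) | CC1=C(C(S(=O)(=O)c2ccccc2)C(=O)/C(C)=C/C=C/C(C)=C/C=C/C=C(C)/C=C/C=C(\C)C2OCC(C)(C)CO2)C(C)(C)C[C@H](O[Si](C)(C)C(C)(C)C)C1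
F4 | step 10 | C7-phenylsulfonyl C8-enol diethyl phosphate (C7=C8, E/Z mixture) | CC1=C(C(S(=O)(=O)c2ccccc2)=C(OP(=O)(OCC)OCC)/C(C)=C/C=C/C(C)=C/C=C/C=C(C)/C=C/C=C(\C)C2OCC(C)(C)CO2)C(C)(C)C[C@H](O[Si](C)(C)C(C)(C)C)C1
F5 | step 4 | ethyl 4-hydroxy-2,6,6-trimethylcyclohex-1-ene-1-carboxylate (racemic) | CC1=C(C(=O)OCC)C(C)(C)CC(O)C1
F6 | step 4 | ethyl (4R)-4-acetoxy-2,6,6-trimethylcyclohex-1-ene-1-carboxylate | CC1=C(C(=O)OCC)C(C)(C)C[C@H](OC(C)=O)C1
F7 | step 4 | ethyl (4S)-4-hydroxy-2,6,6-trimethylcyclohex-1-ene-1-carboxylate | CC1=C(C(=O)OCC)C(C)(C)C[C@@H](O)C1
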